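**Plan**

1. Retrosynthesis: the chain is cut at its C2'–C3' bond (sp3–sp2, B-alkyl Suzuki–Miyaura) into a 2-vinylcyclohexyl silyl ether and a C19 (E)-alkenyl iodide built from (2E,6E)-farnesyl bromide; the vinyl group goes back to a ring CHO; the cyclohexane is then not cyclised but taken back, by a retro-1,2-shift, to an epoxide on a cycloheptane.
2. Enabling feature: in the 1,3,3-trimethylcyclohexanol ring the chain-bearing CH (C2) lies between two fully substituted carbons, the carbinol C1 and the gem-dimethyl C3. Together with the first chain carbon it is the CH–CH of a cycloheptene oxide; a 1,2-shift of either flanking quaternary carbon contracts the seven-membered ring to the cyclohexane and turns the other epoxide carbon into the exocyclic CHO, and both modes give the same product.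
3. Forward: acyclic dienol (Cu-catalysed Grignard opening of (R)-2-methylglycidol, oxidation, methylenation), RCM to the seven-membered ring, silylation, epoxidation, ring contraction 7 → 6, methylenation, hydroboration/Suzuki coupling with the iodide, desilylation.
4. Stereochemistry: the carbinol centre comes from (R)-2-methylglycidol; its silyl ether directs the epoxide to the opposite face, and the ring contraction hands this on, with inversion, to the ring CH (chain trans to OH). Two E-olefins come with farnesyl bromide, the third from syn-hydrozirconation/iodination and a stereoretentive coupling.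

Key step: step 9

Assumption: the four starting materials are bought; (R)-2-methylglycidol is the Sharpless epoxidation product of 2-methylprop-2-en-1-ol, should it have to be made.

**Route**

Step 1
Reactants: 1 ethyl 3,3-dimethylpent-4-enoate
Product: 2 3,3-dimethylpent-4-en-1-ol
Conditions: LiAlH4, Et2O, 0 °C to rt
Reagents that add atoms: none
Why: Hydride reduction of an unhindered ester; the neopentyl vinyl group is inert.

Step 2
Reactants: 2 3,3-dimethylpent-4-en-1-ol
Product: 3 5-bromo-3,3-dimethylpent-1-ene
Conditions: CBr4, PPh3, CH2Cl2, 0 °C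
Reagents that add atoms: carbon tetrabromide, BrC(Br)(Br)Br
Why: Appel reaction turns the primary alcohol into the bromide under neutral conditions without touching the alkene.

Step 3
Reactants: 3 5-bromo-3,3-dimethylpent-1-ene; 4 (R)-2-methylglycidol
Product: 6 (S)-2,6,6-trimethyloct-7-ene-1,2-diol, via Grignard reagent 5 (not isolated)
Conditions: Mg, THF, rt (5, 2.2 equiv); then 4, CuI (10 mol%), THF, −30 to 0 °C; aq. NH4Cl
Reagents that add atoms: none
Why: Copper-catalysed Grignard opening of the 2,2-disubstituted epoxide occurs at the unsubstituted CH2 (SN2), so the quaternary carbinol centre of 4 is carried over untouched (the descriptor becomes S only through the change of CIP ranks), the first equivalent of 5 being spent on the hydroxyl.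

Step 4
Reactants: 6 (S)-2,6,6-trimethyloct-7-ene-1,2-diol
Product: 7 (S)-2-hydroxy-2,6,6-trimethyloct-7-enal
Conditions: IBX, DMSO, rt; used crude
Reagents that add atoms: none
Why: IBX oxidises the primary hydroxyl of a 1,2-diol to the aldehyde without glycol cleavage, and the α-carbon is quaternary, so nothing can epimerise.

Step 5
Reactants: 7 (S)-2-hydroxy-2,6,6-trimethyloct-7-enal
Product: 8 (S)-3,7,7-trimethylnona-1,8-dien-3-ol
Conditions: Ph3PCH3Br (2.5 equiv), KOtBu (2.5 equiv), THF, 0 °C to rt
Reagents that add atoms: methyltriphenylphosphonium bromide, C[P+](c1ccccc1)(c1ccccc1)c1ccccc1.[Br-]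
Why: Wittig methylenation of the aldehyde (the tertiary alkoxide is tolerated with excess ylide) should give the tertiary allylic alcohol with the stereocentre unchanged.

Step 6
Reactants: 8 (S)-3,7,7-trimethylnona-1,8-dien-3-ol
Product: 9 (S)-1,4,4-trimethylcyclohept-2-en-1-ol
Conditions: Grubbs II (5 mol%), CH2Cl2 (0.005 M), 40 °C
Reagents that add atoms: none
Why: Ring-closing metathesis of a 1,8-diene whose two vinyl groups sit on fully substituted carbons (Thorpe–Ingold help, free allylic OH aids initiation) should close the cis-cycloheptene, and the hindered product alkene should not re-enter metathesis.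

Step 7
Reactants: 9 (S)-1,4,4-trimethylcyclohept-2-en-1-ol
Product: 10 tert-butyldimethyl{[(1S)-1,4,4-trimethylcyclohept-2-en-1-yl]oxy}silane
Conditions: TBSOTf, 2,6-lutidine, CH2Cl2, −78 to 0 °C
Reagents that add atoms: tert-butyldimethylsilyl trifluoromethanesulfonate, CC(C)(C)[Si](C)(C)OS(=O)(=O)C(F)(F)F
Why: A silyl triflate with a hindered pyridine base silylates tertiary alcohols; the bulky silyl ether is the helper that later directs the epoxidation, tames the oxygen during the rearrangement and protects the aldol-type product.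

Step 8
Reactants: 10 tert-butyldimethyl{[(1S)-1,4,4-trimethylcyclohept-2-en-1-yl]oxy}silane
Product: 11 tert-butyldimethyl{[(1S,2S,7S)-2,6,6-trimethyl-8-oxabicyclo[5.1.0]octan-2-yl]oxy}silane (epoxide oxygen trans to the siloxy group, cis to the C2 methyl)
Conditions: mCPBA, NaHCO3, CH2Cl2, 0 °C; any syn-epoxide removed by chromatography
Reagents that add atoms: 3-chloroperoxybenzoic acid, OOC(=O)c1cccc(Cl)c1
Why: Prilezhaev epoxidation, in which the peracid is expected to approach the alkene face opposite the allylic C–OSi bond (the siloxy group being the pseudoaxial, shielding substituent, and allylic ethers directing peracids anti), which sets both epoxide carbons as 1S,7S.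

Step 9
Reactants: 11 tert-butyldimethyl{[(1S,2S,7S)-2,6,6-trimethyl-8-oxabicyclo[5.1.0]octan-2-yl]oxy}silane
Product: 12 (1S,2S)-2-[(tert-butyldimethylsilyl)oxy]-2,6,6-trimethylcyclohexane-1-carbaldehyde
Conditions: methylaluminium bis(4-bromo-2,6-di-tert-butylphenoxide) (MABR, 2 equiv), CH2Cl2, −78 to −20 °C; aq. NaF
Reagents that add atoms: none
Why: The bulky, oxophilic aluminium Lewis acid binds the epoxide oxygen, one epoxide C–O bond ionises while the ring bond on the neighbouring epoxide carbon migrates to it from the face opposite the departing oxygen, and that oxygen ends as the aldehyde C=O (Meinwald rearrangement; the closest known reaction types are the organoaluminium-promoted rearrangement of 2,3-epoxy silyl ethers to β-siloxy aldehydes and the Lewis-acid ring contraction of cycloalkene oxides to cycloalkanecarbaldehydes). The six-membered ring is not closed by an exo or endo cyclisation but by this suprafacial 1,2-shift of a ring carbon, which contracts the cycloheptane and expels one epoxide carbon as the formyl group. The new stereocentre, C1 of the cyclohexane, is set by inversion at the migration terminus, so the formyl carbon ends on the face that carried the epoxide oxygen, trans to the siloxy group, while the carbinol carbon keeps its S configuration whether it migrates (with retention) or stays. Because the epoxide CH–CH is flanked by two fully substituted carbons, cleavage of either C–O bond (with shift of the siloxy-bearing carbon or of the gem-dimethyl carbon) gives the same (1S,2S)-aldehyde, so no regiocontrol of the ionisation is needed. The selectivity that is needed is shift of a ring carbon over shift of hydride or of a methyl group; it rests on the push of the aluminium alkoxide towards the carbonyl, on the high migratory aptitude of the two fully substituted carbons and on a reagent that is neither nucleophilic nor protic, while the silyl ether keeps the C2 oxygen from acting as a pinacol donor and blocks retro-aldol of the product.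

Step 10
Reactants: 12 (1S,2S)-2-[(tert-butyldimethylsilyl)oxy]-2,6,6-trimethylcyclohexane-1-carbaldehyde
Product: 13 tert-butyl{[(1S,2S)-2-ethenyl-1,3,3-trimethylcyclohexyl]oxy}dimethylsilane
Conditions: Ph3PCH3Br, KHMDS, THF, −78 to 0 °C
Reagents that add atoms: methyltriphenylphosphonium bromide, C[P+](c1ccccc1)(c1ccccc1)c1ccccc1.[Br-]
Why: Wittig methylenation with salt-free ylide at low temperature; the α-hydrogen lies between two fully substituted carbons, so olefination is expected to outrun enolisation and the ring CH configuration should be kept.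

Step 11
Reactants: 14 1-(trimethylsilyl)propyne; 15 (2E,6E)-1-bromo-3,7,11-trimethyldodeca-2,6,10-triene (farnesyl bromide)
Product: 17 trimethyl[(5E,9E)-6,10,14-trimethylpentadeca-5,9,13-trien-1-yn-1-yl]silane, via lithiated silylpropyne 16 (not isolated)
Conditions: n-BuLi, THF, −78 to −20 °C; then 15, −78 to 0 °C
Reagents that add atoms: none
Why: Alkylation of the propargylic lithium of 14 by the primary allylic bromide at its α-carbon (SN2) adds the three-carbon alkyne and leaves both E-olefins of the farnesyl unit untouched.

Step 12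
Reactants: 17 trimethyl[(5E,9E)-6,10,14-trimethylpentadeca-5,9,13-trien-1-yn-1-yl]silane
Product: 18 (5E,9E)-6,10,14-trimethylpentadeca-5,9,13-trien-1-yne
Conditions: K2CO3 (cat.), MeOH, rt
Reagents that add atoms: none
Why: Base-catalysed protodesilylation of an alkynylsilane.

Step 13
Reactants: 18 (5E,9E)-6,10,14-trimethylpentadeca-5,9,13-trien-1-yne
Product: 20 (6E,10E)-7,11,15-trimethylhexadeca-6,10,14-trien-2-yne, via lithium acetylide 19 (not isolated)
Conditions: n-BuLi, THF, −78 °C; then MeI, to rt
Reagents that add atoms: iodomethane, CI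
Why: Deprotonation of the terminal alkyne and SN2 methylation of the acetylide.

Step 14
Reactants: 20 (6E,10E)-7,11,15-trimethylhexadeca-6,10,14-trien-2-yne
Product: 22 (2E,6E,10E)-2-iodo-7,11,15-trimethylhexadeca-2,6,10,14-tetraene, via alkenylzirconocene chloride 21 (not isolated)
Conditions: Cp2Zr(H)Cl (2 equiv), THF, rt to 40 °C; then I2, 0 °C
Reagents that add atoms: iodine, II
Why: Hydrozirconation adds H and Zr syn across the alkyne and, after equilibration with excess reagent, should place zirconium on the methyl-bearing carbon, and iodinolysis with retention then gives the (E)-2-iodoalkene while the trisubstituted olefins stay inert.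

Step 15
Reactants: 13 tert-butyl{[(1S,2S)-2-ethenyl-1,3,3-trimethylcyclohexyl]oxy}dimethylsilane; 22 (2E,6E,10E)-2-iodo-7,11,15-trimethylhexadeca-2,6,10,14-tetraene
Product: 24 tert-butyldimethyl{[(1S,2S)-1,3,3-trimethyl-2-[(3E,7E,11E)-3,8,12,16-tetramethylheptadeca-3,7,11,15-tetraen-1-yl]cyclohexyl]oxy}silane, via B-alkyl-9-BBN 23 (not isolated)
Conditions: 9-BBN, THF, rt to 50 °C; then 22, PdCl2(dppf) (5 mol%), AsPh3, Cs2CO3, DMF–H2O, rt
Reagents that add atoms: none
Why: Anti-Markovnikov hydroboration of the only alkene of 13 followed by B-alkyl Suzuki–Miyaura coupling with the alkenyl iodide, which proceeds with retention of olefin geometry and so should deliver the third E-olefin.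

Step 16
Reactants: 24 tert-butyldimethyl{[(1S,2S)-1,3,3-trimethyl-2-[(3E,7E,11E)-3,8,12,16-tetramethylheptadeca-3,7,11,15-tetraen-1-yl]cyclohexyl]oxy}silane
Product: 25 (1S,2S)-1,3,3-trimethyl-2-[(3E,7E,11E)-3,8,12,16-tetramethylheptadeca-3,7,11,15-tetraen-1-yl]cyclohexan-1-ol (CNP0273209.1)
Conditions: TBAF, THF, 60 °C
Reagents that add atoms: none
Why: Fluoride cleaves the Si–O bond without acid, so the tertiary alcohol and the polyene (prone to cation–olefin cyclisation under acid) should survive.

**Compound list**

1 | ethyl 3,3-dimethylpent-4-enoate | CCOC(=O)CC(C)(C)C=C | starting material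
2 | 3,3-dimethylpent-4-en-1-ol | OCCC(C)(C)C=C | intermediate
3 | 5-bromo-3,3-dimethylpent-1-ene | BrCCC(C)(C)C=C | intermediate
4 | (R)-2-methylglycidol, [(2R)-2-methyloxiran-2-yl]methanol | OC[C@]1(C)CO1 | starting material
5 | (3,3-dimethylpent-4-en-1-yl)magnesium bromide | C=CC(C)(C)CC[Mg]Br | intermediate
6 | (S)-2,6,6-trimethyloct-7-ene-1,2-diol | OC[C@@](C)(O)CCCC(C)(C)C=C | intermediate
7 | (S)-2-hydroxy-2,6,6-trimethyloct-7-enal | O=C[C@@](C)(O)CCCC(C)(C)C=C | intermediate
8 | (S)-3,7,7-trimethylnona-1,8-dien-3-ol | C=C[C@@](C)(O)CCCC(C)(C)C=C | intermediate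
9 | (S)-1,4,4-trimethylcyclohept-2-en-1-ol | C[C@@]1(O)C=CC(C)(C)CCC1 | intermediate
10 | tert-butyldimethyl{[(1S)-1,4,4-trimethylcyclohept-2-en-1-yl]oxy}silane | C[C@@]1(O[Si](C)(C)C(C)(C)C)C=CC(C)(C)CCC1 | intermediate
11 | tert-butyldimethyl{[(1S,2S,7S)-2,6,6-trimethyl-8-oxabicyclo[5.1.0]octan-2-yl]oxy}silane | C[C@@]1(O[Si](C)(C)C(C)(C)C)[C@H]2O[C@H]2C(C)(C)CCC1 | intermediate
12 | (1S,2S)-2-[(tert-butyldimethylsilyl)oxy]-2,6,6-trimethylcyclohexane-1-carbaldehyde | O=C[C@H]1C(C)(C)CCC[C@]1(C)O[Si](C)(C)C(C)(C)C | intermediate
13 | tert-butyl{[(1S,2S)-2-ethenyl-1,3,3-trimethylcyclohexyl]oxy}dimethylsilane | C=C[C@H]1C(C)(C)CCC[C@]1(C)O[Si](C)(C)C(C)(C)C | intermediate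
14 | 1-(trimethylsilyl)propyne | CC#C[Si](C)(C)C | starting material
15 | (2E,6E)-1-bromo-3,7,11-trimethyldodeca-2,6,10-triene | CC(C)=CCC/C(C)=C/CC/C(C)=C/CBr | starting material
16 | [3-(trimethylsilyl)prop-2-yn-1-yl]lithium | [Li]CC#C[Si](C)(C)C | intermediate
17 | trimethyl[(5E,9E)-6,10,14-trimethylpentadeca-5,9,13-trien-1-yn-1-yl]silane | CC(C)=CCC/C(C)=C/CC/C(C)=C/CCC#C[Si](C)(C)C | intermediate
18 | (5E,9E)-6,10,14-trimethylpentadeca-5,9,13-trien-1-yne | CC(C)=CCC/C(C)=C/CC/C(C)=C/CCC#C | intermediate
19 | [(5E,9E)-6,10,14-trimethylpentadeca-5,9,13-trien-1-yn-1-yl]lithium | CC(C)=CCC/C(C)=C/CC/C(C)=C/CCC#C[Li] | intermediate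
20 | (6E,10E)-7,11,15-trimethylhexadeca-6,10,14-trien-2-yne | CC(C)=CCC/C(C)=C/CC/C(C)=C/CCC#CC | intermediate
21 | chlorobis(cyclopentadienyl)[(2E,6E,10E)-7,11,15-trimethylhexadeca-2,6,10,14-tetraen-2-yl]zirconium | CC(C)=CCC/C(C)=C/CC/C(C)=C/CC/C=C(\C)[Zr](Cl)(C1C=CC=C1)C1C=CC=C1 | intermediate
22 | (2E,6E,10E)-2-iodo-7,11,15-trimethylhexadeca-2,6,10,14-tetraene | CC(C)=CCC/C(C)=C/CC/C(C)=C/CC/C=C(\C)I | intermediate
23 | 9-{2-[(1S,2S)-2-[(tert-butyldimethylsilyl)oxy]-2,6,6-trimethylcyclohexyl]ethyl}-9-borabicyclo[3.3.1]nonane | B1(CC[C@H]2C(C)(C)CCC[C@]2(C)O[Si](C)(C)C(C)(C)C)C3CCCC1CCC3 | intermediate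
24 | tert-butyldimethyl{[(1S,2S)-1,3,3-trimethyl-2-[(3E,7E,11E)-3,8,12,16-tetramethylheptadeca-3,7,11,15-tetraen-1-yl]cyclohexyl]oxy}silane | CC(C)=CCC/C(C)=C/CC/C(C)=C/CC/C=C(\C)CC[C@H]1C(C)(C)CCC[C@]1(C)O[Si](C)(C)C(C)(C)C | intermediate
25 | (1S,2S)-1,3,3-trimethyl-2-[(3E,7E,11E)-3,8,12,16-tetramethylheptadeca-3,7,11,15-tetraen-1-yl]cyclohexan-1-ol | CC(C)=CCC/C(C)=C/CC/C(C)=C/CC/C=C(\C)CC[C@H]1C(C)(C)CCC[C@]1(C)O | target

**Count and risks**

Total steps: 16. Longest linear sequence: 12 steps (steps 1–10, 15, 16, from 1 to 25); the iodide 22 is made in a four-step side branch (steps 11–14).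

Steps most likely to fail:

1. Step 9 (ring contraction). The epoxide may isomerise by hydride shift to the α-siloxy cycloheptanone, a methyl group of the gem-dimethyl carbon may migrate instead of a ring carbon, or the β-siloxy aldehyde may lose silanol under the Lewis acid to give the conjugated cyclohexenecarbaldehyde. Fallback: an oxidative ring contraction of the alkene itself, which sets out from 10 and bypasses 11. Thallium(III) nitrate trihydrate in methanol (buffered, 0 °C) should add thallium to the alkene face away from the siloxy group and methanol anti to it. In this trans adduct a ring C–C bond, never a hydrogen, lies anti to the C–Tl bond, so dethallation should proceed with 1,2-shift of the ring carbon (both regiochemistries of the addition converge, as in step 9) to the dimethyl acetal tert-butyl{[(1S,2S)-2-(dimethoxymethyl)-1,3,3-trimethylcyclohexyl]oxy}dimethylsilane F1. Mild hydrolysis (oxalic acid on wet silica gel, CH2Cl2) of the acetal then comes back to the route at 12.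

2. Step 8 (epoxidation). The peracid may attack the alkene face syn to the siloxy group, because the bias between OSi and CH3 on the allylic quaternary carbon is only steric; the syn-epoxide would lead to the C1 epimer of 12. Fallback: set the configuration by hydroxyl direction and two inversions, starting from 9. VO(acac)2/t-BuOOH (CH2Cl2, 0 °C) should give the syn-epoxy alcohol (1R,2S,7R)-2,6,6-trimethyl-8-oxabicyclo[5.1.0]octan-2-ol F2. Opening with 48% HBr (CHCl3, 0 °C) places bromide anti to the epoxide oxygen, mainly at the carbon next to the gem-dimethyl group, to give (1S,2S,3S)-3-bromo-1,4,4-trimethylcycloheptane-1,2-diol F3 with some of the regioisomer (1S,2S,3R)-2-bromo-1,4,4-trimethylcycloheptane-1,3-diol F4. Silver-assisted semipinacol rearrangement (AgBF4, CH2Cl2, −20 °C), in which the ring bond anti to C–Br migrates, should funnel both bromohydrins into (1S,2S)-2-hydroxy-2,6,6-trimethylcyclohexane-1-carbaldehyde F5. Silylation (TBSOTf, 2,6-lutidine) then comes back to the route at 12.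

3. Step 14 (hydrozirconation). Hydrometalation may be incompletely regioselective, with zirconium partly on C3 of the methyl alkyne, which would give a regioisomeric iodide that is hard to remove. Fallback: a silicon route with fixed regiochemistry, starting from 17 and bypassing 18–21. Trans-hydroalumination of the silylalkyne with DIBAL-H in heptane (50 °C) should give the α-silyl alkenylalane diisobutyl[(1E,5E,9E)-6,10,14-trimethyl-1-(trimethylsilyl)pentadeca-1,5,9,13-tetraen-1-yl]alumane F6 (not isolated). Ate-complex formation with MeLi and methylation with MeI, with retention, gives the vinylsilane trimethyl[(2E,6E,10E)-7,11,15-trimethylhexadeca-2,6,10,14-tetraen-2-yl]silane F7. Iododesilylation with retention (NIS, MeCN–ClCH2CN, 0 °C) comes back to the route at 22.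

**Further compounds**

F1 | step 9 | tert-butyl{[(1S,2S)-2-(dimethoxymethyl)-1,3,3-trimethylcyclohexyl]oxy}dimethylsilane | COC(OC)[C@H]1C(C)(C)CCC[C@]1(C)O[Si](C)(C)C(C)(C)C
F2 | step 8 | (1R,2S,7R)-2,6,6-trimethyl-8-oxabicyclo[5.1.0]octan-2-ol | C[C@@]1(O)[C@@H]2O[C@@H]2C(C)(C)CCC1
F3 | step 8 | (1S,2S,3S)-3-bromo-1,4,4-trimethylcycloheptane-1,2-diol | C[C@@]1(O)[C@H](O)[C@@H](Br)C(C)(C)CCC1
F4 | step 8 | (1S,2S,3R)-2-bromo-1,4,4-trimethylcycloheptane-1,3-diol | C[C@@]1(O)[C@@H](Br)[C@H](O)C(C)(C)CCC1
F5 | step 8 | (1S,2S)-2-hydroxy-2,6,6-trimethylcyclohexane-1-carbaldehyde | O=C[C@H]1C(C)(C)CCC[C@]1(C)O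
F6 | step 14 | diisobutyl[(1E,5E,9E)-6,10,14-trimethyl-1-(trimethylsilyl)pentadeca-1,5,9,13-tetraen-1-yl]alumane | CC(C)=CCC/C(C)=C/CC/C(C)=C/CC/C=C(\[Al](CC(C)C)CC(C)C)[Si](C)(C)C
F7 | step 14 | trimethyl[(2E,6E,10E)-7,11,15-trimethylhexadeca-2,6,10,14-tetraen-2-yl]silane | CC(C)=CCC/C(C)=C/CC/C(C)=C/CC/C=C(\C)[Si](C)(C)C
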